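**Plan**

- Retrosynthesis: the two C6–O ester bonds are cut first, giving the C6-epimeric amino alcohol and a bis-O-tosyl α-truxillic diacid (head-to-tail photodimer of ferulic acid). In each alkaloid unit C4a–C5 is cut next, then C4=C4a, the N–acyl bond and C7–C7a.
- Enabling feature (cyclopenta[c]pyridine numbering): with C6 as a ketone and the C3 lactam carbonyl conjugated to C4=C4a, C5 is an enolisable α-carbon and C4a a β-carbon. Ring B (C4a–C5–C6–C7–C7a) therefore closes by a five-membered enolate Michael addition that also creates the C4 methyl centre.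
- Forward: an iridium-catalysed allylic alkylation joins C7–C7a; N-methacryloylation and ring-closing metathesis build ring A (the unsaturated lactam); the Michael closure builds ring B; LiAlH4 gives the amino alcohol; two such units are esterified onto the cyclobutane diacid and the phenols are freed.
- Stereochemistry: C7a from the chiral iridium catalyst; C4a from the tether (cis fusion); C4 from convex-face protonation of the lactam enolate; C7 by equilibration α to the ketone; C6 by convex-face hydride delivery followed by Mitsunobu inversion; the cyclobutane from the E-alkenes and the crystal packing.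

Key step: step 7

Assumption: the (Sa,S,S) antipode of the binaphthyl bis(1-phenylethyl)phosphoramidite is taken to give the 3R product in step 4, following the usual facial model for this ligand family; if the first run shows the opposite sense, the mirror-image ligand is used and nothing else changes.

**Route**

Step 1
Reactants: 1 tert-butyl methylcarbamate; 2 (E)-1,4-dichlorobut-2-ene
Product: 3 tert-butyl [(2E)-4-chlorobut-2-en-1-yl](methyl)carbamate
Conditions: NaH, DMF, 0 °C; added to 2 (3 equiv), 0 °C → rt
Reagents that add atoms: none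
Why: N-alkylation of the sodium carbamate by SN2 displacement of one primary allylic chloride; the threefold excess of the symmetrical dichloride should hold back the second substitution, and the E geometry is kept.

Step 2
Reactants: 3 tert-butyl [(2E)-4-chlorobut-2-en-1-yl](methyl)carbamate
Product: 5 tert-butyl [(2E)-4-hydroxybut-2-en-1-yl](methyl)carbamate, via allylic acetate 4 (not isolated)
Conditions: KOAc, DMF, 60 °C; then K2CO3 (cat.), MeOH, rt
Reagents that add atoms: potassium acetate, CC(=O)[O-].[K+]
Why: SN2 displacement of the primary allylic chloride by acetate followed by base-catalysed transesterification with methanol should free the allylic alcohol without touching the carbamate.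

Step 3
Reactants: 5 tert-butyl [(2E)-4-hydroxybut-2-en-1-yl](methyl)carbamate
Product: 6 (2E)-4-[(tert-butoxycarbonyl)(methyl)amino]but-2-en-1-yl methyl carbonate
Conditions: ClCO2Me, pyridine, CH2Cl2, 0 °C
Reagents that add atoms: methyl chloroformate, COC(=O)Cl
Why: O-acylation of the primary alcohol gives the methyl carbonate, the usual leaving group for iridium-catalysed allylic substitution because it ionises irreversibly with loss of CO2.

Step 4
Reactants: 6 (2E)-4-[(tert-butoxycarbonyl)(methyl)amino]but-2-en-1-yl methyl carbonate; 7 tert-butyl 2-methyl-3-oxobutanoate (racemic, 1.5 equiv)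
Product: 8 tert-butyl (3R)-2-acetyl-3-{[(tert-butoxycarbonyl)(methyl)amino]methyl}-2-methylpent-4-enoate (both C2 epimers)
Conditions: [Ir(cod)Cl]2 (2 mol%), (Sa,S,S)-O,O'-(1,1'-binaphthyl-2,2'-diyl) N,N-bis(1-phenylethyl)phosphoramidite (4 mol%), TBD (10 mol%), LiOt-Bu (1.5 equiv), THF, rt
Reagents that add atoms: none
Why: Iridium-catalysed asymmetric allylic alkylation, in which the cyclometalated monovalent iridium–phosphoramidite complex ionises the E-carbonate to an allyl complex that the lithium enolate attacks at the substituted terminus; this gives the branched product and sets C7a (3R here) under catalyst control, while the configuration of the quaternary carbon does not matter because that centre is lost on decarboxylation.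

Step 5
Reactants: 8 tert-butyl (3R)-2-acetyl-3-{[(tert-butoxycarbonyl)(methyl)amino]methyl}-2-methylpent-4-enoate; 9 methacryloyl chloride
Product: 12 N-[(2R)-2-ethenyl-3-methyl-4-oxopentyl]-N,2-dimethylprop-2-enamide (both C3 epimers), via keto acid ammonium trifluoroacetate 10 (not isolated), via amino ketone trifluoroacetate 11 (not isolated)
Conditions: TFA, CH2Cl2, 0 → 35 °C; evaporate; then 9, 2 M aq. NaOH, CH2Cl2, 0 °C
Reagents that add atoms: none
Why: Acidolysis removes the Boc group and the tert-butyl ester, the β-keto acid loses CO2, and the ammonium salt is N-acylated under Schotten–Baumann conditions as soon as it is neutralised, so that acylation should outrun ring closure of the secondary amine onto the ketone; C7 comes out as both epimers, which is accepted because step 7 equilibrates this centre.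

Step 6
Reactants: 12 N-[(2R)-2-ethenyl-3-methyl-4-oxopentyl]-N,2-dimethylprop-2-enamide
Product: 13 (5R)-1,3-dimethyl-5-(3-oxobutan-2-yl)-5,6-dihydropyridin-2(1H)-one (both epimers at the side-chain carbon, which is C7)
Conditions: second-generation Grubbs catalyst (H2IMes)(PCy3)Cl2Ru=CHPh (5 mol%), toluene, 80 °C
Reagents that add atoms: none
Why: Ring-closing metathesis of the vinyl group with the 1,1-disubstituted methacrylamide alkene closes the six-membered α-methyl unsaturated lactam (ring A) with loss of ethene, a standard entry to 3-methyl-5,6-dihydropyridin-2-ones that tolerates the ketone and leaves C7a untouched.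

Step 7
Reactants: 13 (5R)-1,3-dimethyl-5-(3-oxobutan-2-yl)-5,6-dihydropyridin-2(1H)-one
Product: 14 (4R,4aR,7S,7aR)-2,4,7-trimethylhexahydro-1H-cyclopenta[c]pyridine-3,6(2H,4H)-dione
Conditions: KOt-Bu (0.3 equiv), t-BuOH/THF (1:1), 0 °C → rt; AcOH quench at 0 °C
Reagents that add atoms: none
Why: KOt-Bu deprotonates the ketone reversibly on both sides, but only the methyl-side (C5) enolate can reach the β-carbon C4a of the α-methyl unsaturated lactam, so it adds in an intramolecular Michael reaction, and the lactam enolate so formed is protonated by t-BuOH, which returns the alkoxide and keeps the base catalytic. The closest known reaction type is the base-mediated intramolecular Michael addition of a ketone enolate to an α,β-unsaturated lactam or ester. Ring B (C4a–C5–C6–C7–C7a, the cyclopentanone) closes in the 5-exo-trig mode, the C4=C4a double bond lying outside the new ring. C4a is controlled by the three-atom tether hanging from C7a, which can bridge only to its own face and so gives the cis ring fusion; C4 is controlled by protonation of the bicyclic lactam enolate on the convex face (the face of H4a, away from C5), which leaves the methyl on the concave face; C7 is controlled thermodynamically, because this ketone α-centre epimerises under the same conditions and should settle with its methyl on the convex face, trans to C1. The step needs regioselectivity between the two enolates, which ring size secures, and kinetic protonation at C4 without later epimerisation, which the much lower acidity of the lactam α-hydrogen compared with the ketone α-hydrogens, the substoichiometric base and the low temperature should secure.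

Step 8
Reactants: 14 (4R,4aR,7S,7aR)-2,4,7-trimethylhexahydro-1H-cyclopenta[c]pyridine-3,6(2H,4H)-dione
Product: 15 (4R,4aS,6S,7S,7aR)-2,4,7-trimethyloctahydro-1H-cyclopenta[c]pyridin-6-ol (6-epi-incarvilline)
Conditions: LiAlH4 (4 equiv), THF, −78 °C → reflux; H2O, aq. NaOH work-up
Reagents that add atoms: none
Why: Hydride reduction with LiAlH4, in which the ketone is reduced first at low temperature from the convex face (that of H4a and H7a) because the concave face is screened by C1 and C4 of ring A, giving the 6S alcohol, and the tertiary lactam is then reduced to the N-methyl amine on heating; the C4a descriptor changes from R to S only because the substituent ranking changes.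

Step 9
Reactants: 16 ferulic acid
Product: 17 (2E)-3-{3-methoxy-4-[(4-methylphenyl)sulfonyloxy]phenyl}prop-2-enoic acid
Conditions: TsCl, aq. NaOH, THF, 0 °C → rt; then aq. HCl
Reagents that add atoms: p-toluenesulfonyl chloride, Cc1ccc(cc1)S(=O)(=O)Cl
Why: Schotten–Baumann sulfonylation of the phenoxide, any mixed anhydride at the carboxylate being hydrolysed back in the aqueous base; the tosylate protects the phenol for the Mitsunobu step and is expected to give a crystal packing suited to head-to-tail photodimerisation.

Step 10
Reactants: 17 (2E)-3-{3-methoxy-4-[(4-methylphenyl)sulfonyloxy]phenyl}prop-2-enoic acid (two molecules)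
Product: 18 (1α,2α,3β,4β)-2,4-bis{3-methoxy-4-[(4-methylphenyl)sulfonyloxy]phenyl}cyclobutane-1,3-dicarboxylic acid
Conditions: hν (high-pressure Hg lamp, Pyrex), crystalline powder suspended in hexane, rt
Reagents that add atoms: none
Why: Topochemical [2+2] photocycloaddition in the solid state, in which antiparallel (head-to-tail) stacked E-alkenes of neighbouring molecules join to the centrosymmetric α-truxillic diacid, so the four ring stereocentres follow from the alkene geometry and the packing and the achiral product needs no resolution.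

Step 11
Reactants: 15 (4R,4aS,6S,7S,7aR)-2,4,7-trimethyloctahydro-1H-cyclopenta[c]pyridin-6-ol (2.2 equiv); 18 (1α,2α,3β,4β)-2,4-bis{3-methoxy-4-[(4-methylphenyl)sulfonyloxy]phenyl}cyclobutane-1,3-dicarboxylic acid
Product: 19 bis[(4R,4aS,6R,7S,7aR)-2,4,7-trimethyloctahydro-1H-cyclopenta[c]pyridin-6-yl] (1α,2α,3β,4β)-2,4-bis{3-methoxy-4-[(4-methylphenyl)sulfonyloxy]phenyl}cyclobutane-1,3-dicarboxylate
Conditions: PPh3, DIAD, THF, 0 °C → rt
Reagents that add atoms: none
Why: Double Mitsunobu esterification, in which each carboxylate displaces the oxyphosphonium leaving group at C6 in an SN2 step with inversion (6S to 6R), placing both ester oxygens on the convex face as in the target, while the tertiary amines and the aryl tosylates should not interfere.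

Step 12
Reactants: 19 bis-O-tosyl diester from step 11
Product: 20 bis[(4R,4aS,6R,7S,7aR)-2,4,7-trimethyloctahydro-1H-cyclopenta[c]pyridin-6-yl] (1α,2α,3β,4β)-2,4-bis(4-hydroxy-3-methoxyphenyl)cyclobutane-1,3-dicarboxylate (CNP0283097.2, incarvillateine)
Conditions: Na(Hg) (5% Na), Na2HPO4, MeOH, −20 → 0 °C
Reagents that add atoms: none
Why: Reductive cleavage of the two aryl sulfonate S–O bonds by electron transfer from sodium amalgam frees the phenols, and the phosphate buffer keeps the methoxide concentration too low for transesterification of the hindered cyclobutane esters or epimerisation α to them.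

**Compound list**

1 | tert-butyl methylcarbamate | CNC(=O)OC(C)(C)C | starting material
2 | (E)-1,4-dichlorobut-2-ene | ClC/C=C/CCl | starting material
3 | tert-butyl [(2E)-4-chlorobut-2-en-1-yl](methyl)carbamate | CN(C/C=C/CCl)C(=O)OC(C)(C)C | intermediate
4 | (2E)-4-[(tert-butoxycarbonyl)(methyl)amino]but-2-en-1-yl acetate (not isolated) | CN(C/C=C/COC(C)=O)C(=O)OC(C)(C)C | intermediate
5 | tert-butyl [(2E)-4-hydroxybut-2-en-1-yl](methyl)carbamate | CN(C/C=C/CO)C(=O)OC(C)(C)C | intermediate
6 | (2E)-4-[(tert-butoxycarbonyl)(methyl)amino]but-2-en-1-yl methyl carbonate | CN(C/C=C/COC(=O)OC)C(=O)OC(C)(C)C | intermediate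
7 | tert-butyl 2-methyl-3-oxobutanoate (racemic) | CC(=O)C(C)C(=O)OC(C)(C)C | starting material
8 | tert-butyl (3R)-2-acetyl-3-{[(tert-butoxycarbonyl)(methyl)amino]methyl}-2-methylpent-4-enoate (both C2 epimers) | CC(=O)C(C)(C(=O)OC(C)(C)C)[C@@H](C=C)CN(C)C(=O)OC(C)(C)C | intermediate
9 | methacryloyl chloride | C=C(C)C(Cl)=O | starting material
10 | (3R)-2-acetyl-2-methyl-3-[(methylazaniumyl)methyl]pent-4-enoic acid trifluoroacetate (both C2 epimers, not isolated) | CC(=O)C(C)(C(=O)O)[C@@H](C=C)C[NH2+]C.[O-]C(=O)C(F)(F)F | intermediate
11 | (2R)-2-ethenyl-N,3-dimethyl-4-oxopentan-1-aminium trifluoroacetate (both C3 epimers, not isolated) | CC(=O)C(C)[C@@H](C=C)C[NH2+]C.[O-]C(=O)C(F)(F)F | intermediate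
12 | N-[(2R)-2-ethenyl-3-methyl-4-oxopentyl]-N,2-dimethylprop-2-enamide (both C3 epimers) | CC(=O)C(C)[C@@H](C=C)CN(C)C(=O)C(C)=C | intermediate
13 | (5R)-1,3-dimethyl-5-(3-oxobutan-2-yl)-5,6-dihydropyridin-2(1H)-one (both epimers at the side-chain carbon C7) | CC(=O)C(C)[C@@H]1CN(C)C(=O)C(C)=C1 | intermediate
14 | (4R,4aR,7S,7aR)-2,4,7-trimethylhexahydro-1H-cyclopenta[c]pyridine-3,6(2H,4H)-dione | O=C1C[C@@H]2[C@@H](CN(C)C(=O)[C@@H]2C)[C@@H]1C | intermediate
15 | (4R,4aS,6S,7S,7aR)-2,4,7-trimethyloctahydro-1H-cyclopenta[c]pyridin-6-ol (6-epi-incarvilline) | O[C@H]1C[C@@H]2[C@@H](CN(C)C[C@@H]2C)[C@@H]1C | intermediate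
16 | ferulic acid | COc1cc(/C=C/C(=O)O)ccc1O | starting material
17 | (2E)-3-{3-methoxy-4-[(4-methylphenyl)sulfonyloxy]phenyl}prop-2-enoic acid | COc1cc(/C=C/C(=O)O)ccc1OS(=O)(=O)c1ccc(C)cc1 | intermediate
18 | (1α,2α,3β,4β)-2,4-bis{3-methoxy-4-[(4-methylphenyl)sulfonyloxy]phenyl}cyclobutane-1,3-dicarboxylic acid | COc1cc([C@H]2[C@H](C(=O)O)[C@H](c3ccc(OS(=O)(=O)c4ccc(C)cc4)c(OC)c3)[C@H]2C(=O)O)ccc1OS(=O)(=O)c1ccc(C)cc1 | intermediate
19 | bis[(4R,4aS,6R,7S,7aR)-2,4,7-trimethyloctahydro-1H-cyclopenta[c]pyridin-6-yl] (1α,2α,3β,4β)-2,4-bis{3-methoxy-4-[(4-methylphenyl)sulfonyloxy]phenyl}cyclobutane-1,3-dicarboxylate | COc1cc([C@H]2[C@H](C(=O)O[C@@H]3C[C@@H]4[C@@H](CN(C)C[C@@H]4C)[C@@H]3C)[C@H](c3ccc(OS(=O)(=O)c4ccc(C)cc4)c(OC)c3)[C@H]2C(=O)O[C@@H]2C[C@@H]3[C@@H](CN(C)C[C@@H]3C)[C@@H]2C)ccc1OS(=O)(=O)c1ccc(C)cc1 | intermediate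
20 | bis[(4R,4aS,6R,7S,7aR)-2,4,7-trimethyloctahydro-1H-cyclopenta[c]pyridin-6-yl] (1α,2α,3β,4β)-2,4-bis(4-hydroxy-3-methoxyphenyl)cyclobutane-1,3-dicarboxylate (CNP0283097.2, incarvillateine) | COc1cc([C@H]2[C@H](C(=O)O[C@@H]3C[C@@H]4[C@@H](CN(C)C[C@@H]4C)[C@@H]3C)[C@H](c3ccc(O)c(OC)c3)[C@H]2C(=O)O[C@@H]2C[C@@H]3[C@@H](CN(C)C[C@@H]3C)[C@@H]2C)ccc1O | target

**Count and risks**

Total step count: 12. Longest linear sequence: 10 steps (steps 1–8, 11 and 12); the diacid branch (steps 9 and 10) has 2 steps.

Step 7 is the most exposed step. The lactam is a weak acceptor, so the addition may be slow enough for γ-deprotonation at C7a to migrate the alkene and erase the only preformed stereocentre. Protonation at C4 may also lose its facial preference or be followed by epimerisation. The fallback sets out from 13. The ketone is deprotonated kinetically on the methyl side and silylated (LiN(SiMe3)2, Me3SiCl, THF, −78 °C) to the silyl enol ether (5R)-1,3-dimethyl-5-{3-[(trimethylsilyl)oxy]but-3-en-2-yl}-5,6-dihydropyridin-2(1H)-one F2. An intramolecular Mukaiyama–Michael addition under Lewis-acid activation of the lactam carbonyl (Me3SiOTf, 20 mol%, CH2Cl2, −78 °C, aqueous work-up) then closes the same C4a–C5 bond without free base. It should give (4R,4aR,7aR)-2,4,7-trimethylhexahydro-1H-cyclopenta[c]pyridine-3,6(2H,4H)-dione as its C7 epimers F3. Brief K2CO3/MeOH treatment equilibrates only the ketone α-centre and rejoins the route at 14.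

Step 4 is the second risk. The fully substituted enolate carbon may attack slowly and partly at the unsubstituted allyl terminus, giving the linear isomer, and enantioselectivity may erode with this carbamate-bearing aliphatic electrophile. The fallback sets out from 6 and runs the allylation under the same catalyst with the less hindered tert-butyl 3-oxobutanoate. This should give tert-butyl (3R)-2-acetyl-3-{[(tert-butoxycarbonyl)(methyl)amino]methyl}pent-4-enoate F1. C-Methylation of its β-keto ester (MeI, K2CO3, acetone) builds the quaternary carbon after the stereocentre and rejoins the route at 8.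

Step 11 is the third risk. The activated oxyphosphonium at the hindered secondary C6 may eliminate instead of being displaced, or the reaction may stall at the mono-ester because the second carboxylate sits on a crowded cyclobutane. The fallback sets out from 15 and inverts C6 on the alkaloid alone by a Mitsunobu reaction with 4-nitrobenzoic acid (PPh3, DIAD, THF). This gives (4R,4aS,6R,7S,7aR)-2,4,7-trimethyloctahydro-1H-cyclopenta[c]pyridin-6-yl 4-nitrobenzoate F4, which is methanolysed (K2CO3 cat., MeOH) to (4R,4aS,6R,7S,7aR)-2,4,7-trimethyloctahydro-1H-cyclopenta[c]pyridin-6-ol F5. Diacid 18 is converted with oxalyl chloride and catalytic DMF into (1α,2α,3β,4β)-2,4-bis{3-methoxy-4-[(4-methylphenyl)sulfonyloxy]phenyl}cyclobutane-1,3-dicarbonyl dichloride F6. Acylation of F5 with F6 (pyridine, DMAP, CH2Cl2), with retention at C6, rejoins the route at 19.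

**Further compounds**

F1 | step 4 | tert-butyl (3R)-2-acetyl-3-{[(tert-butoxycarbonyl)(methyl)amino]methyl}pent-4-enoate (both C2 epimers) | CC(=O)C(C(=O)OC(C)(C)C)[C@@H](C=C)CN(C)C(=O)OC(C)(C)C
F2 | step 7 | (5R)-1,3-dimethyl-5-{3-[(trimethylsilyl)oxy]but-3-en-2-yl}-5,6-dihydropyridin-2(1H)-one (both side-chain epimers) | C=C(O[Si](C)(C)C)C(C)[C@@H]1CN(C)C(=O)C(C)=C1
F3 | step 7 | (4R,4aR,7aR)-2,4,7-trimethylhexahydro-1H-cyclopenta[c]pyridine-3,6(2H,4H)-dione (both C7 epimers) | O=C1C[C@@H]2[C@@H](CN(C)C(=O)[C@@H]2C)C1C
F4 | step 11 | (4R,4aS,6R,7S,7aR)-2,4,7-trimethyloctahydro-1H-cyclopenta[c]pyridin-6-yl 4-nitrobenzoate | O=C(O[C@@H]1C[C@@H]2[C@@H](CN(C)C[C@@H]2C)[C@@H]1C)c1ccc([N+](=O)[O-])cc1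
F5 | step 11 | (4R,4aS,6R,7S,7aR)-2,4,7-trimethyloctahydro-1H-cyclopenta[c]pyridin-6-ol (incarvilline) | O[C@@H]1C[C@@H]2[C@@H](CN(C)C[C@@H]2C)[C@@H]1C
F6 | step 11 | (1α,2α,3β,4β)-2,4-bis{3-methoxy-4-[(4-methylphenyl)sulfonyloxy]phenyl}cyclobutane-1,3-dicarbonyl dichloride | COc1cc([C@H]2[C@H](C(=O)Cl)[C@H](c3ccc(OS(=O)(=O)c4ccc(C)cc4)c(OC)c3)[C@H]2C(=O)Cl)ccc1OS(=O)(=O)c1ccc(C)cc1
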